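The steps thought possible turn one form of the initiator into another and one form of the monomer into another, so c(initiator) + c(living end) + c(spent initiator) stays at the charge of initiator, and c(free monomer) + c(monomer in chains) + c(uncatalysed product) stays at the charge of free monomer.

| setting | epsilon | theta | beta | east | south-east | north |
|---|---|---|---|---|---|---|
| free monomer | 1.4 mM | 2.2 mM | 1 mM | 1.0 mM | 1.0 mM | 1.0 mM |
| initiator | 4.1 µM | 4.1 µM | 6.1 µM | 4.1 µM | 4.1 µM | 4.1 µM |
| temperature | −10 °C | 23 °C | −10 °C | 5 °C | −25 °C | 35 °C |
| remark | run made earlier | run made earlier | run made earlier |  |  |  |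
| time |  |  |  | 6.0 min | 6.0 min | 6.0 min |

- epsilon (time / min: monomer in chains / %): 2.00: 4.5; 3.00: 9.7; 5.00: 20.9; 6.00: 27.6; 8.00: 39.1; 10.0: 48.0
- theta (time / s: monomer in chains / %): 20.0: 3.4; 40.0: 6.8; 60.0: 7.8; 80.0: 8.3; 90.0: 8.7; 120: 8.4
- beta (time / min: monomer in chains / %): 0.833: 1.4; 3.00: 10.2; 4.00: 16.5; 6.00: 29.3; 10.0: 50.3

(scatter of a reading: 0.3 percentage points)

- the earlier runs were read with a standard deviation of 0.3 percentage points
- steps thought possible: free monomer + living end -> monomer in chains + living end; initiator -> spent initiator; free monomer + initiator -> living end + monomer in chains; free monomer -> uncatalysed product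

- the flask that comes out highest in amount of monomer in chains, in percent of the free monomer charged, or "all alike" when all lie within 1.5 percentage points (east / south-east / north / all alike)
- monomer in chains at the end, in percent of the free monomer charged, east
- monomer in chains at the end, in percent of the free monomer charged, south-east
- monomer in chains at the end, in percent of the free monomer charged, north

The initiator is charged in far smaller amount than the free monomer. I assume that c(initiator) barely falls, which makes initiation pseudo-first-order in free monomer. Then c(living end) grows with a, the time integral of the fraction of free monomer left, and the chain fraction equals (a/tg)², where tg is the growth time, proportional to one over the square root of c(free monomer)·c(initiator). The uncatalysed fraction equals a/τ, where τ is the loss time. Both products read the same a, so uncatalysed fraction over the square root of chain fraction stays at r = tg/τ, the split ratio.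

Epsilon's first reading gives tg = 9.43 min, and beta, scaled to epsilon's charge, gives 9.68 min. Epsilon's last readings, through the monomer balance, give τ = 25.2 min. Theta's rise to its plateau gives τ = 19.8 s and tg = 68.2 s. These two temperatures set the slopes: 8920 K for tg squared and 10200 K for τ.

For east I reckon tg = 4.47 min and τ = 3.09 min, so r = 1.45. Solving the balance, in which a/tg climbs towards 0.511, gives 23.8% in east at the asked time. South-east has tg = 31.1 min, longer than the time given, so I reckon 3.73%, with r = 0.117. North has r = 10.9, so I reckon 0.842%.

The forecast, holding that “initiator decay beats initiation”, named east, with 31% in east, 2.8% in south-east and 0.5% in north.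

The flasks give east highest, with 24.8% in east, 4.48% in south-east and 1.14% in north.

    free monomer + living end → monomer in chains + living end, rate k1*[living end]*[free monomer] (k = 6700 L mol⁻¹ s⁻¹, Ea = 25.0 kJ mol⁻¹)
    initiator → spent initiator (k = 1.50 × 10⁻⁵ s⁻¹, Ea = 86.0 kJ mol⁻¹)
    free monomer + initiator → living end + monomer in chains (k = 1.10 L mol⁻¹ s⁻¹, Ea = 46.0 kJ mol⁻¹)
    free monomer → uncatalysed product (k = 0.00530 s⁻¹, Ea = 81.0 kJ mol⁻¹)
    (constants at 5 °C)

The ratio barely moves with time in east and in south-east. In east, uncatalysed fraction over the square root of chain fraction reads 1.39 at 3.00 min and 1.40 at 6.00 min, against the reckoned 1.45. South-east reads 0.127 at 6.00 min and 0.130 at 60.0 min, against 0.117. North reads 9.26 at 6.00 min, against 10.9, and the uncatalysed step is the main reason for its low yield: without that step, north's 1.14% of monomer in chains becomes >99.9%.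

The data stem from a simulated flask with made-up constants.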